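**Retrosynthetic overview**
- The acetonyl group, the C5 ketone and the C6 tertiary alcohol are carried as a 2-methylfuran fused to the seven-membered ring and released last (oxidative furan opening, then conjugate reduction with kinetic protonation at C4). The (E)-enol ester and C16 come from 1,4-reduction/O-acylation of a furan-conjugated enal.
- The seven-membered ring is closed third, by an oxidative Heck reaction of the furan C–H onto an enal attached to C13.
- The pyran ring is closed second, in the key step: an enantioselective reductive Heck cyclisation that breaks the mirror symmetry of a cyclohexa-2,5-diene and fixes C15 (and so C10 and C13) absolutely. C6–OH follows by hydration of the resulting furyl enol ether.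
- The cyclohexane ring is the benzene ring of methyl 4-acetylbenzoate, dearomatised first by Birch reductive methylation (quaternary C13, C10–H).
- Ring order: six-membered carbocycle (from the arene), then pyran, then cycloheptanone.

Locants used below (own numbering): C1H3–C2(=O)–C3H2–C4H–C5(=O)–C6(OH)–C7H2–O8–C9Me2–C10H–C11H2–C12H2–C13(Me)–C14H2–C15H; ring bonds C15–C6, C15–C10, C13–C16, C16–C4; side chain C16–C17H=C18H–O-acyl.

Assumption: (R)-BINAP gives the drawn sense of induction in step 6; if it gives the opposite, (S)-BINAP is used.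

**Step 1**
Reactants: 1 methyl 4-acetylbenzoate
Product: 2 methyl 4-(2-hydroxypropan-2-yl)benzoate
Conditions: MeMgBr (1.05 equiv), THF, −78 °C; then H2O
Reagents that add atoms: methylmagnesium bromide, C[Mg]Br
Why: Grignard addition; at −78 °C the aryl ketone reacts much faster than the aryl ester, and no stereocentre is formed.

**Step 2**
Reactants: 2 methyl 4-(2-hydroxypropan-2-yl)benzoate
Product: 4 methyl cis-4-(2-hydroxypropan-2-yl)-1-methylcyclohexa-2,5-diene-1-carboxylate, via dilithium dienolate 3 (not isolated)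
Conditions: Li (2.3 equiv), NH3(l)–THF, −78 °C (no added alcohol); then MeI; then H2O
Reagents that add atoms: iodomethane, CI
Why: Birch reductive alkylation: the ester-stabilised dianion is protonated at C10 by the substrate's own hydroxyl (the resulting alkoxide cannot leave, so the benzylic C–O bond survives), and the enolate is C-methylated anti to the bulky C10 substituent, giving the achiral cis diene (ester and carbinol chain on one face; minor trans isomer removed).

**Step 3**
Reactants: 5 1-(5-methylfuran-2-yl)ethan-1-one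
Product: 7 2-diazo-1-(5-methylfuran-2-yl)ethan-1-one, via trifluoroacetyl diketone 6 (not isolated)
Conditions: LiN(SiMe3)2, THF, −78 °C; CF3CO2CH2CF3; then MsN3, Et3N, H2O, MeCN, rt
Reagents that add atoms: methanesulfonyl azide, CS(=O)(=O)N=[N+]=[N-]
Why: Detrifluoroacetylative Regitz diazo transfer: the methyl ketone is activated as its trifluoroacetyl derivative, which takes up the diazo group and loses the trifluoroacetyl group.

**Step 4**
Reactants: 4 methyl cis-4-(2-hydroxypropan-2-yl)-1-methylcyclohexa-2,5-diene-1-carboxylate, 7 2-diazo-1-(5-methylfuran-2-yl)ethan-1-one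
Product: 8 methyl cis-1-methyl-4-{2-[2-(5-methylfuran-2-yl)-2-oxoethoxy]propan-2-yl}cyclohexa-2,5-diene-1-carboxylate
Conditions: Rh2(OAc)4 (1 mol%), CH2Cl2, rt, slow addition of 7
Reagents that add atoms: none
Why: Rhodium-carbenoid O–H insertion, which for an acceptor carbenoid is faster than cyclopropanation of the cis-disubstituted ring alkenes and tolerates the tertiary alcohol; no stereocentre is touched.

**Step 5**
Reactants: 8 methyl cis-1-methyl-4-{2-[2-(5-methylfuran-2-yl)-2-oxoethoxy]propan-2-yl}cyclohexa-2,5-diene-1-carboxylate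
Product: 10 (Z)-enol triflate of 8 (C6–OTf cis to O8 across C6=C7), via potassium Z-enolate 9 (not isolated)
Conditions: KN(SiMe3)2, THF, −78 °C; then PhNTf2
Reagents that add atoms: N-phenylbis(trifluoromethanesulfonimide), O=S(=O)(N(c1ccccc1)S(=O)(=O)C(F)(F)F)C(F)(F)F
Why: Enolate O-triflation; the O–CH2 group is the only enolisable position, and potassium chelation by the ether oxygen gives the Z enolate, the geometry that lets C6 reach the ring.

**Step 6 (key step)**
Reactants: 10 (Z)-enol triflate of 8
Product: 11 methyl (4aS,6R,8aR)-1,1,6-trimethyl-4-(5-methylfuran-2-yl)-4a,5,6,8a-tetrahydro-1H-isochromene-6-carboxylate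
Conditions: Pd(OAc)2 (5 mol%), (R)-BINAP (7.5 mol%), HCO2Na (1.5 equiv), DMF, 60 °C
Reagents that add atoms: none
Why: Proposed new method: the alkenyl triflate adds oxidatively to zerovalent palladium, 6-exo syn-carbopalladation takes one of the two enantiotopic ring alkenes (chosen by the chiral bisphosphine; the tether on C10 forces C6 onto the face cis to C9, which sets C15 and makes C10 and C13 stereogenic), and because the C14–Pd intermediate has no syn β-hydrogen (C13 is quaternary, H15 is anti) it is reduced by formate; the closest known reactions are the asymmetric Heck desymmetrisation of cyclohexa-2,5-dienes and the asymmetric reductive Heck (hydroarylation) reaction.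

**Step 7**
Reactants: 11 methyl (4aS,6R,8aR)-1,1,6-trimethyl-4-(5-methylfuran-2-yl)-4a,5,6,8a-tetrahydro-1H-isochromene-6-carboxylate
Product: 12 methyl (4aS,6S,8aR)-1,1,6-trimethyl-4-(5-methylfuran-2-yl)-4a,5,6,7,8,8a-hexahydro-1H-isochromene-6-carboxylate
Conditions: H2 (1 atm), RhCl(PPh3)3 (5 mol%), benzene–EtOH, rt
Reagents that add atoms: none
Why: Homogeneous hydrogenation; RhCl(PPh3)3 reduces the cis-disubstituted C11=C12 alkene and leaves the trisubstituted furyl enol ether and the furan untouched.

**Step 8**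
Reactants: 12 methyl (4aS,6S,8aR)-1,1,6-trimethyl-4-(5-methylfuran-2-yl)-4a,5,6,7,8,8a-hexahydro-1H-isochromene-6-carboxylate
Product: 14 methyl (4R,4aS,6S,8aR)-4-hydroxy-1,1,6-trimethyl-4-(5-methylfuran-2-yl)octahydro-1H-isochromene-6-carboxylate, via tertiary hydroperoxide 13 (not isolated)
Conditions: Mn(dpm)3 (dpm = dipivaloylmethanato, 10 mol%), PhSiH3, O2 (1 atm), i-PrOH–CH2Cl2, 0 °C; then PPh3
Reagents that add atoms: dioxygen, O=O
Why: Mukaiyama hydration (metal-hydride hydrogen-atom transfer): H adds to C7 to give the tertiary furfuryl radical at C6, which O2 traps on the convex face of the cis-fused bicycle (cis to H15 and H10), setting C6 with the hydroxyl exo and the furan on the face that can later reach C16.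

**Step 9**
Reactants: 14 methyl (4R,4aS,6S,8aR)-4-hydroxy-1,1,6-trimethyl-4-(5-methylfuran-2-yl)octahydro-1H-isochromene-6-carboxylate
Product: 15 (4R,4aS,6S,8aR)-4-hydroxy-1,1,6-trimethyl-4-(5-methylfuran-2-yl)octahydro-1H-isochromene-6-carbaldehyde
Conditions: i-Bu2AlH (2.2 equiv), CH2Cl2, −78 °C; then aq. potassium sodium tartrate
Reagents that add atoms: none
Why: Partial ester reduction; the tetrahedral aluminate of this α-quaternary ester does not collapse at −78 °C, so the aldehyde is released only on work-up.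

**Step 10**
Reactants: 15 (4R,4aS,6S,8aR)-4-hydroxy-1,1,6-trimethyl-4-(5-methylfuran-2-yl)octahydro-1H-isochromene-6-carbaldehyde
Product: 16 (2E)-3-[(4R,4aS,6S,8aR)-4-hydroxy-1,1,6-trimethyl-4-(5-methylfuran-2-yl)octahydro-1H-isochromen-6-yl]prop-2-enal
Conditions: Ph3P=CHCHO, toluene, 90 °C
Reagents that add atoms: (triphenylphosphoranylidene)acetaldehyde, O=CC=P(c1ccccc1)(c1ccccc1)c1ccccc1
Why: Wittig olefination with a stabilised ylide gives the E enal; the aldehyde has no α-hydrogen, so heating is harmless.

**Step 11**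
Reactants: 16 (2E)-3-[(4R,4aS,6S,8aR)-4-hydroxy-1,1,6-trimethyl-4-(5-methylfuran-2-yl)octahydro-1H-isochromen-6-yl]prop-2-enal
Product: 17 tricyclic furan dienal (furan C4–C16 bond; exocyclic C16=C17–CHO)
Conditions: Pd(OAc)2 (10 mol%), p-benzoquinone (1.2 equiv), NaOAc, dioxane–DMSO, 50 °C
Reagents that add atoms: none
Why: Fujiwara–Moritani (oxidative Heck) cyclisation: divalent palladium metalates the electron-rich furan β-position, 7-exo insertion of the enal puts the furan on C16 (the β-carbon), and β-hydride elimination of H16 restores the enal; only the furan β-carbon next to C5 can reach, and the exo C6 hydroxyl cannot.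

**Step 12**
Reactants: 17 tricyclic furan dienal
Product: 19 furan-fused (E)-enol 3-methylbut-2-enoate, via E-silyl enol ether 18 (not isolated)
Conditions: [(Ph3P)CuH]6, Me3SiCl, 2,6-lutidine, THF, −40 °C; then Me2C=CHCOF, n-Bu4N[Ph3SiF2] (cat.), −78 °C
Reagents that add atoms: 3-methylbut-2-enoyl fluoride, CC(C)=CC(F)=O
Why: Copper hydride conjugate reduction with silyl trapping, then fluoride-catalysed O-acylation: hydride enters C16 on the face opposite the C13 methyl group (the face external nucleophiles take in this ring system), leaving the side chain on the natural face, and the β,β-disubstituted enal reacts only as its s-trans conformer, so the enolate, the silyl enol ether and the enol ester are all E.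

**Step 13**
Reactants: 19 furan-fused (E)-enol 3-methylbut-2-enoate
Product: 21 target hydroxy diketone enol ester, via Z-enedione 20 (not isolated)
Conditions: mCPBA (1.0 equiv), CH2Cl2, 0 °C; then Zn, AcOH, 0 °C, 10 min
Reagents that add atoms: 3-chloroperoxybenzoic acid, OOC(=O)c1cccc(Cl)c1
Why: Achmatowicz-type oxidative opening of the furfuryl alcohol to the cis-enedione (the trisubstituted furan is far more electron-rich than the enol ester or the enoate), then zinc conjugate reduction; the C5 enol is protonated kinetically at C4 on the exo face carrying the C6 hydroxyl, which puts the acetonyl group trans to both the hydroxyl and the C16 side chain as in the target, and the short acidic contact avoids epimerisation.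

**Compound list**
1 | methyl 4-acetylbenzoate | CC(=O)c1ccc(cc1)C(=O)OC | starting material
2 | methyl 4-(2-hydroxypropan-2-yl)benzoate | CC(C)(O)c1ccc(cc1)C(=O)OC | intermediate
3 | dilithium alkoxide–ester dienolate from 2 | [Li+].[Li+].COC([O-])=C1C=CC(C=C1)C(C)(C)[O-] | intermediate
4 | methyl cis-4-(2-hydroxypropan-2-yl)-1-methylcyclohexa-2,5-diene-1-carboxylate | CC(C)(O)[C@@H]1C=C[C@@](C)(C=C1)C(=O)OC | intermediate
5 | 1-(5-methylfuran-2-yl)ethan-1-one | CC(=O)c1ccc(C)o1 | starting material
6 | 4,4,4-trifluoro-1-(5-methylfuran-2-yl)butane-1,3-dione | Cc1ccc(o1)C(=O)CC(=O)C(F)(F)F | intermediate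
7 | 2-diazo-1-(5-methylfuran-2-yl)ethan-1-one | Cc1ccc(o1)C(=O)C=[N+]=[N-] | intermediate
8 | methyl cis-1-methyl-4-{2-[2-(5-methylfuran-2-yl)-2-oxoethoxy]propan-2-yl}cyclohexa-2,5-diene-1-carboxylate | Cc1ccc(o1)C(=O)COC(C)(C)[C@@H]2C=C[C@@](C)(C=C2)C(=O)OC | intermediate
9 | potassium (Z)-enolate of 8 | [K+].Cc1ccc(o1)/C([O-])=C/OC(C)(C)[C@@H]2C=C[C@@](C)(C=C2)C(=O)OC | intermediate
10 | (Z)-enol triflate of 8 | Cc1ccc(o1)/C(OS(=O)(=O)C(F)(F)F)=C/OC(C)(C)[C@@H]2C=C[C@@](C)(C=C2)C(=O)OC | intermediate
11 | methyl (4aS,6R,8aR)-1,1,6-trimethyl-4-(5-methylfuran-2-yl)-4a,5,6,8a-tetrahydro-1H-isochromene-6-carboxylate | Cc1ccc(o1)C2=COC(C)(C)[C@@H]3C=C[C@@](C)(C[C@@H]32)C(=O)OC | intermediate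
12 | methyl (4aS,6S,8aR)-1,1,6-trimethyl-4-(5-methylfuran-2-yl)-4a,5,6,7,8,8a-hexahydro-1H-isochromene-6-carboxylate | Cc1ccc(o1)C2=COC(C)(C)[C@@H]3CC[C@@](C)(C[C@@H]32)C(=O)OC | intermediate
13 | 4-hydroperoxy analogue of 14 | Cc1ccc(o1)[C@]2(OO)COC(C)(C)[C@@H]3CC[C@@](C)(C[C@@H]32)C(=O)OC | intermediate
14 | methyl (4R,4aS,6S,8aR)-4-hydroxy-1,1,6-trimethyl-4-(5-methylfuran-2-yl)octahydro-1H-isochromene-6-carboxylate | Cc1ccc(o1)[C@]2(O)COC(C)(C)[C@@H]3CC[C@@](C)(C[C@@H]32)C(=O)OC | intermediate
15 | (4R,4aS,6S,8aR)-4-hydroxy-1,1,6-trimethyl-4-(5-methylfuran-2-yl)octahydro-1H-isochromene-6-carbaldehyde | Cc1ccc(o1)[C@]2(O)COC(C)(C)[C@@H]3CC[C@@](C)(C[C@@H]32)C=O | intermediate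
16 | (2E)-3-[(4R,4aS,6S,8aR)-4-hydroxy-1,1,6-trimethyl-4-(5-methylfuran-2-yl)octahydro-1H-isochromen-6-yl]prop-2-enal | Cc1ccc(o1)[C@]2(O)COC(C)(C)[C@@H]3CC[C@@](C)(C[C@@H]32)/C=C/C=O | intermediate
17 | tricyclic furan dienal (furan C4 bonded to C16; C16=C17–CHO, formyl cis to the furan) | Cc1cc2c(o1)[C@]3(O)COC(C)(C)[C@@H]4CC[C@@](C)(C[C@@H]43)/C2=C/C=O | intermediate
18 | (E)-trimethylsilyl enol ether of the C16-reduced aldehyde | Cc1cc2c(o1)[C@]3(O)COC(C)(C)[C@@H]4CC[C@@](C)(C[C@@H]43)[C@H]2/C=C/O[Si](C)(C)C | intermediate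
19 | furan-fused (E)-enol 3-methylbut-2-enoate (target with C2–C5 still tied up as the 2-methylfuran) | Cc1cc2c(o1)[C@]3(O)COC(C)(C)[C@@H]4CC[C@@](C)(C[C@@H]43)[C@H]2/C=C/OC(=O)C=C(C)C | intermediate
20 | (Z)-ene-1,4-dione (C3=C4) from furan opening | CC(=O)/C=C1\C(=O)[C@]2(O)COC(C)(C)[C@@H]3CC[C@@](C)(C[C@@H]32)[C@H]1/C=C/OC(=O)C=C(C)C | intermediate
21 | target hydroxy diketone enol ester | CC(=O)C[C@@H]1C(=O)[C@]2(O)COC(C)(C)[C@@H]3CC[C@@](C)(C[C@@H]32)[C@H]1/C=C/OC(=O)C=C(C)C | target

**Step count**
Total: 13 steps. Longest linear sequence: 12 steps (1 to 21; step 3 prepares reagent 7 separately).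

**Three steps most likely to fail, with fallbacks**

Step 6 (enantioselective reductive Heck). The risks are low enantioselection, reduction of the alkenyl–palladium before insertion, and a 3-exo insertion of the C14–Pd into the second ring alkene. The fallback breaks the symmetry with a carbene organocatalyst instead and sets out from 4. Alcohol 4 is etherified with ethyl diazoacetate (Rh2(OAc)4) to the ethyl alkoxyacetate F1. The more reactive alkoxyacetate ester is reduced (i-Bu2AlH, −78 °C) to the alkoxyacetaldehyde F2. A chiral aminoindanol-derived triazolium carbene then adds the acyl group across one ring alkene (desymmetrising hydroacylation) to give the bicyclic pyranone F3. Kinetic enolisation towards C7 and triflation (KN(SiMe3)2, PhNTf2) give the enol triflate F4. Negishi coupling with (5-methylfuran-2-yl)zinc chloride and Pd(PPh3)4 returns to the route at 11.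

Step 11 (oxidative Heck closure of the seven-membered ring). The risks are the modest nucleophilicity of the furan β-position, the strain of the reactive conformer (C6 and C16 both axial), and palladium-induced cleavage at the tertiary furfuryl alcohol. The fallback makes the C4–C16 bond by a redox-neutral addition to an alkyne and sets out from 15. Aldehyde 15 is converted with dimethyl (1-diazo-2-oxopropyl)phosphonate (K2CO3, MeOH) into the terminal alkyne F5. Deprotonation (n-BuLi, 2.2 equiv) and formylation with DMF give the ynal F6. A 7-exo-dig hydroarylation by the furan, catalysed by (Ph3P)AuNTf2, returns to the route at 17.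

Step 12 (conjugate reduction and E-selective enol ester formation). The risks are sluggish hydride addition to the hindered, furan-conjugated β-carbon, 1,2-reduction, and loss of enolate geometry. The fallback separates the C16 and alkene-geometry problems and sets out from 17. Organocatalytic transfer hydrogenation (Hantzsch ester, (2S,5S)-5-benzyl-2-tert-butyl-3-methylimidazolidin-4-one trichloroacetate) gives the saturated aldehyde F7 with C16 set by catalyst and substrate. Nonaflation and elimination (C4F9SO2F, phosphazene base) convert it to the terminal alkyne F8. Hydroboration with pinacolborane and Cp2Zr(H)Cl (cat.) gives the (E)-alkenylboronate F9. Copper-mediated oxidative coupling with 3-methylbut-2-enoic acid (Cu(OAc)2, Et3N, O2, 4 Å sieves) returns to the route at 19 with the E geometry fixed by the boronate.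

**Further compounds**
F1 | step 6 | methyl cis-4-[2-(2-ethoxy-2-oxoethoxy)propan-2-yl]-1-methylcyclohexa-2,5-diene-1-carboxylate | CCOC(=O)COC(C)(C)[C@@H]1C=C[C@@](C)(C=C1)C(=O)OC
F2 | step 6 | methyl cis-1-methyl-4-[2-(2-oxoethoxy)propan-2-yl]cyclohexa-2,5-diene-1-carboxylate | O=CCOC(C)(C)[C@@H]1C=C[C@@](C)(C=C1)C(=O)OC
F3 | step 6 | methyl (4aS,6R,8aR)-1,1,6-trimethyl-4-oxo-3,4,4a,5,6,8a-hexahydro-1H-isochromene-6-carboxylate | O=C2COC(C)(C)[C@@H]3C=C[C@@](C)(C[C@@H]32)C(=O)OC
F4 | step 6 | methyl (4aS,6R,8aR)-1,1,6-trimethyl-4-[(trifluoromethanesulfonyl)oxy]-4a,5,6,8a-tetrahydro-1H-isochromene-6-carboxylate | O=S(=O)(OC2=COC(C)(C)[C@@H]3C=C[C@@](C)(C[C@@H]32)C(=O)OC)C(F)(F)F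
F5 | step 11 | (4R,4aS,6S,8aR)-6-ethynyl-1,1,6-trimethyl-4-(5-methylfuran-2-yl)octahydro-1H-isochromen-4-ol | Cc1ccc(o1)[C@]2(O)COC(C)(C)[C@@H]3CC[C@@](C)(C[C@@H]32)C#C
F6 | step 11 | 3-[(4R,4aS,6S,8aR)-4-hydroxy-1,1,6-trimethyl-4-(5-methylfuran-2-yl)octahydro-1H-isochromen-6-yl]prop-2-ynal | Cc1ccc(o1)[C@]2(O)COC(C)(C)[C@@H]3CC[C@@](C)(C[C@@H]32)C#CC=O
F7 | step 12 | saturated tricyclic furan aldehyde (17 with H on C16; side chain CH2CHO) | Cc1cc2c(o1)[C@]3(O)COC(C)(C)[C@@H]4CC[C@@](C)(C[C@@H]43)[C@H]2CC=O
F8 | step 12 | tricyclic furan terminal alkyne (ethynyl on C16) | Cc1cc2c(o1)[C@]3(O)COC(C)(C)[C@@H]4CC[C@@](C)(C[C@@H]43)[C@H]2C#C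
F9 | step 12 | tricyclic furan (E)-alkenyl pinacolboronate | Cc1cc2c(o1)[C@]3(O)COC(C)(C)[C@@H]4CC[C@@](C)(C[C@@H]43)[C@H]2/C=C/B5OC(C)(C)C(C)(C)O5
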